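The dihydropyran ring is cut at C4–C3 and O1–C2. The feature exploited is that O1–C8a–C4a–C4 (phenol oxygen, two carbons of benzo ring A, naphthyl-bearing benzylic carbon) is the oxadiene of an o-quinone methide, and C3–C2 is a vinyl unit. A chiral phosphoric acid turns a racemic carbinol into this planar dearomatised species and guides its hetero-Diels–Alder reaction with benzyl vinylcarbamate. One operation closes the ring, makes both bonds and fixes C4 as S. The precursor is an o-hydroxybenzhydrol bearing the 4,5-dimethoxynaphthyl group, with the future C5 oxygen masked as a benzyl ether. C2 is then rebuilt: lactol, acetate, trans-selective methylation, hydrogenolysis.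

Key step: step 5

Assumption: chroman numbering (O1, C2, C3, C4, C4a, C5–C8, C8a; ring A = benzo ring) is used throughout, and the enantiomer of the catalyst that delivers the 4S series is identified in a first run.

Step 1
Reactants: 1 naphthalene-1,8-diol
Product: 2 1,8-dimethoxynaphthalene
Conditions: MeI (3 equiv), K2CO3, DMF, 40 °C
Reagents that add atoms: iodomethane, CI
Why: Double Williamson ether synthesis, in which carbonate deprotonates both peri-phenols and excess unhindered methyl iodide with gentle heating also alkylates the hydrogen-bonded second hydroxyl.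

Step 2
Reactants: 2 1,8-dimethoxynaphthalene
Product: 3 1-bromo-4,5-dimethoxynaphthalene
Conditions: NBS (1.0 equiv), MeCN, 0 °C → rt, dark
Reagents that add atoms: N-bromosuccinimide, O=C1CCC(=O)N1Br
Why: Electrophilic aromatic bromination with NBS in a polar solvent goes para to a methoxy group, and one equivalent should stop at the monobromide because a second bromine would have to enter the crowded peri position next to the first.

Step 3
Reactants: 4 2,6-dihydroxybenzaldehyde
Product: 5 2-(benzyloxy)-6-hydroxybenzaldehyde
Conditions: BnBr (1.0 equiv), K2CO3 (1.0 equiv), acetone, reflux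
Reagents that add atoms: benzyl bromide, BrCc1ccccc1
Why: Williamson ether synthesis held at the mono-ether, since only one hydroxyl of 4 at a time can chelate the formyl oxygen and the other is alkylated first, whereas the hydroxyl left in 5 is chelated and much less nucleophilic.

Step 4
Reactants: 3 1-bromo-4,5-dimethoxynaphthalene; 5 2-(benzyloxy)-6-hydroxybenzaldehyde
Product: 8 rac-3-(benzyloxy)-2-[(4,5-dimethoxynaphthalen-1-yl)(hydroxy)methyl]phenol, via sodium phenolate 6 (not isolated), via naphthyllithium 7 (not isolated)
Conditions: 5, NaH, THF, 0 °C; 3, n-BuLi, THF, −78 °C; solutions combined, −78 → 0 °C; aq NH4Cl; Et3N-deactivated silica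
Reagents that add atoms: none
Why: Bromine–lithium exchange followed by 1,2-addition of the aryllithium to the aldehyde, in which prior deprotonation with NaH spares an equivalent of 7, the alkoxide–phenolate formed has no leaving group so no quinone methide can arise in the basic medium, no acidic deprotection of the labile carbinol is ever needed, and the new carbinol centre may be racemic because step 5 erases it.

Step 5
Reactants: 8 rac-3-(benzyloxy)-2-[(4,5-dimethoxynaphthalen-1-yl)(hydroxy)methyl]phenol; 9 benzyl vinylcarbamate
Product: 11 benzyl [(2R,4S)-5-(benzyloxy)-4-(4,5-dimethoxynaphthalen-1-yl)chroman-2-yl]carbamate (2,4-cis), via (E)-o-quinone methide 10 (not isolated)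
Conditions: TRIP [3,3'-bis(2,4,6-triisopropylphenyl)-BINOL hydrogen phosphate] (10 mol %, the enantiomer that gives 11), 9 (2 equiv), 4 Å MS, CH2Cl2, 0 °C, slow addition of 8
Reagents that add atoms: none
Why: The acid protonates the benzylic hydroxyl of 8, water leaves with push from the free ortho-phenol and the 4-methoxy group of the naphthalene, and the planar quinone methide 10 stays hydrogen-bonded through its carbonyl oxygen to the phosphate, whose P=O oxygen holds the N–H of 9; the CH2 terminus of 9 then bonds to C4 and the quinone methide oxygen to C2 in a concerted but asynchronous inverse-demand hetero-Diels–Alder reaction that rearomatises ring A. The closest known reaction type is this very one, the chiral-phosphoric-acid-catalysed [4+2] cycloaddition of o-quinone methides generated in situ from o-hydroxybenzhydrols with enecarbamates, enamides or vinyl ethers. The dihydropyran ring closes in an intermolecular [4+2] mode (four atoms O1–C8a–C4a–C4 plus two atoms C3–C2), which in the stepwise limit ends with a 6-exo-trig attack of the phenol oxygen on the N-acyliminium carbon. C4 (S) is controlled by the catalyst, whose 3,3'-aryl groups leave one face of bound 10 open, and because both enantiomers of 8 collapse to the same achiral 10 the step is enantioconvergent; C2 (R, cis to the naphthyl) follows from the endo placement of the carbamate held by the N–H···O=P contact and is dispensable, since steps 6–8 erase and reset it. The step needs enantioface selectivity at C4, a single quinone methide geometry, head-to-tail regiochemistry and chemoselectivity over self-alkylation of ring A. These should be secured by the single free phenol of 8 (one anchoring point and, with the other oxygen benzylated, no second tautomeric oxadiene), by the catalyst-laden carbonyl oxygen tolerating only the methide hydrogen next to it (E geometry, naphthyl towards C5), by the match of the nucleophilic β-carbon of 9 with the electrophilic C4, and by keeping 8 dilute against an excess of 9.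

Step 6
Reactants: 11 benzyl [(2R,4S)-5-(benzyloxy)-4-(4,5-dimethoxynaphthalen-1-yl)chroman-2-yl]carbamate
Product: 12 (4S)-5-(benzyloxy)-4-(4,5-dimethoxynaphthalen-1-yl)chroman-2-ol (lactol; both C2 epimers)
Conditions: 1 M aq HCl, THF, rt; NaHCO3 before concentration
Reagents that add atoms: water, O
Why: Acid-catalysed hydrolysis of an N-acyl N,O-aminal, in which water captures the cation whichever bond at C2 ionises first (C2–N or C2–O1) and both channels end in the hydroxy-aldehyde that closes to 12, so the nitrogen is removed before any carbon nucleophile is offered (a methyl donor acting on 11 itself could irreversibly trap the ring-opened N-acyliminium ion), while C4 and the benzyl and methyl ethers are untouched and the C2 configuration is irrelevant.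

Step 7
Reactants: 12 (4S)-5-(benzyloxy)-4-(4,5-dimethoxynaphthalen-1-yl)chroman-2-ol
Product: 13 (4S)-5-(benzyloxy)-4-(4,5-dimethoxynaphthalen-1-yl)chroman-2-yl acetate (both C2 epimers)
Conditions: Ac2O, pyridine, DMAP (cat), CH2Cl2, 0 °C → rt
Reagents that add atoms: acetic anhydride, CC(=O)OC(C)=O
Why: Acetylation of a lactol hydroxyl as for an anomeric acetate, since 12 has a single hydroxyl and 4-arylchroman-2-ols rest in the closed form, and the acetate makes the exocyclic C2–O bond the only one a Lewis acid should break, because loss of the ring aryloxide would leave a destabilised acyloxycarbenium ion.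

Step 8
Reactants: 13 (4S)-5-(benzyloxy)-4-(4,5-dimethoxynaphthalen-1-yl)chroman-2-yl acetate; 14 trimethylaluminium
Product: 16 (2R,4S)-5-(benzyloxy)-4-(4,5-dimethoxynaphthalen-1-yl)-2-methylchroman (2,4-trans), via C2 oxocarbenium ion 15 (not isolated)
Conditions: AlMe3 (3 equiv), CH2Cl2, −78 → −20 °C; aq Rochelle salt
Reagents that add atoms: none
Why: Lewis-acid-mediated substitution of a lactol acetate by an organoaluminium reagent through an oxocarbenium ion (C-glycosidation type), in which AlMe3 binds the acetate carbonyl, ionises C2–OAc and the aluminate hands over methyl within the short-lived ion pair; peri strain with the C5 benzyloxy group holds the C4 naphthyl pseudoaxial so that it screens the syn face of C2 and methyl enters anti, giving the 2,4-trans (2R) isomer with equatorial methyl, the same outcome that axial attack on the alternative half-chair predicts.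

Step 9
Reactants: 16 (2R,4S)-5-(benzyloxy)-4-(4,5-dimethoxynaphthalen-1-yl)-2-methylchroman
Product: 17 cladonaphchrom A, (2R,4S)-4-(4,5-dimethoxynaphthalen-1-yl)-2-methylchroman-5-ol
Conditions: H2 (1 atm), 10% Pd/C, EtOAc–MeOH, rt
Reagents that add atoms: none
Why: Catalytic hydrogenolysis of an aryl benzyl ether, the only hydrogenolysable bond present, because C2–O1 is not benzylic and C4 carries only carbon and hydrogen, so both stereocentres and the methyl ethers should remain as set.

Compound list
1 | naphthalene-1,8-diol | Oc1cccc2cccc(O)c12 | starting material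
2 | 1,8-dimethoxynaphthalene | COc1cccc2cccc(OC)c12 | intermediate
3 | 1-bromo-4,5-dimethoxynaphthalene | COc1cccc2c(Br)ccc(OC)c12 | intermediate
4 | 2,6-dihydroxybenzaldehyde | O=Cc1c(O)cccc1O | starting material
5 | 2-(benzyloxy)-6-hydroxybenzaldehyde | O=Cc1c(O)cccc1OCc1ccccc1 | intermediate
6 | sodium 3-(benzyloxy)-2-formylphenolate (not isolated) | [Na+].[O-]c1cccc(OCc2ccccc2)c1C=O | intermediate
7 | (4,5-dimethoxynaphthalen-1-yl)lithium (not isolated) | [Li]c1ccc(OC)c2c(OC)cccc12 | intermediate
8 | rac-3-(benzyloxy)-2-[(4,5-dimethoxynaphthalen-1-yl)(hydroxy)methyl]phenol | COc1cccc2c(C(O)c3c(O)cccc3OCc3ccccc3)ccc(OC)c12 | intermediate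
9 | benzyl vinylcarbamate | C=CNC(=O)OCc1ccccc1 | starting material
10 | (6E)-5-(benzyloxy)-6-[(4,5-dimethoxynaphthalen-1-yl)methylidene]cyclohexa-2,4-dien-1-one (not isolated) | O=C1C=CC=C(OCc2ccccc2)/C1=C\c1ccc(OC)c2c(OC)cccc12 | intermediate
11 | benzyl [(2R,4S)-5-(benzyloxy)-4-(4,5-dimethoxynaphthalen-1-yl)chroman-2-yl]carbamate (2,4-cis) | COc1cccc2c([C@@H]3C[C@H](NC(=O)OCc5ccccc5)Oc4cccc(OCc5ccccc5)c43)ccc(OC)c12 | intermediate
12 | (4S)-5-(benzyloxy)-4-(4,5-dimethoxynaphthalen-1-yl)chroman-2-ol (both C2 epimers) | COc1cccc2c([C@@H]3CC(O)Oc4cccc(OCc5ccccc5)c43)ccc(OC)c12 | intermediate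
13 | (4S)-5-(benzyloxy)-4-(4,5-dimethoxynaphthalen-1-yl)chroman-2-yl acetate (both C2 epimers) | COc1cccc2c([C@@H]3CC(OC(C)=O)Oc4cccc(OCc5ccccc5)c43)ccc(OC)c12 | intermediate
14 | trimethylaluminium | C[Al](C)C | starting material
15 | (4S)-5-(benzyloxy)-4-(4,5-dimethoxynaphthalen-1-yl)-3,4-dihydrochromenylium, the C2 oxocarbenium ion (not isolated) | COc1cccc2c([C@@H]3CC=[O+]c4cccc(OCc5ccccc5)c43)ccc(OC)c12 | intermediate
16 | (2R,4S)-5-(benzyloxy)-4-(4,5-dimethoxynaphthalen-1-yl)-2-methylchroman (2,4-trans) | COc1cccc2c([C@@H]3C[C@@H](C)Oc4cccc(OCc5ccccc5)c43)ccc(OC)c12 | intermediate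
17 | cladonaphchrom A, (2R,4S)-4-(4,5-dimethoxynaphthalen-1-yl)-2-methylchroman-5-ol | COc1cccc2c([C@@H]3C[C@@H](C)Oc4cccc(O)c43)ccc(OC)c12 | target

Total step count: 9
Longest linear sequence: 8 steps (steps 1, 2, 4, 5, 6, 7, 8, 9, from 1 to 17)

Steps most likely to fail

1. Step 5.
- What may go wrong: poor facial discrimination. The methide carbon is flanked by oxygen on both sides, so the preference for the E geometry is smaller than in ordinary o-quinone methides, and reaction through the Z geometry on the same catalyst face would erode the enantiomeric purity. The twisted 1-naphthyl group may also fit the catalyst pocket badly, and Friedel–Crafts self-alkylation of ring A may compete.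
- Fallback: sets out from 3 and 5, returns at 12, and sets C4 by metal catalysis with no quinone methide. A Wittig reaction of 5 with Ph3P=CHCO2Et in hot N,N-diethylaniline gives ethyl (E)-3-[2-(benzyloxy)-6-hydroxyphenyl]prop-2-enoate F1. This isomerises and lactonises in the same pot to 5-(benzyloxy)-2H-chromen-2-one F2. Bromide 3 is taken through 7 with B(OiPr)3 and aqueous acid to (4,5-dimethoxynaphthalen-1-yl)boronic acid F3. Rhodium(I)/Segphos-catalysed asymmetric 1,4-addition of F3 to F2 (dioxane–water, 60 °C, ligand antipode chosen for 4S) should give (4S)-5-(benzyloxy)-4-(4,5-dimethoxynaphthalen-1-yl)chroman-2-one F4. DIBAL-H at −78 °C then reduces F4 to lactol 12.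

2. Step 8.
- What may go wrong: proton loss from C3 of the cation (elimination to the cyclic enol ether). Heterolysis of the C3–C4 bond of the cation towards the strongly stabilised diarylmethyl cation is also possible, which would cost configurational integrity at C4 or send methyl to the wrong carbon. Anti selectivity may also be insufficient.
- Fallback: sets out from 12, returns at 16, and involves no cation, with C2 set by reagent control and a stereospecific ring closure. Excess MeMgBr (THF, 0 °C) adds to the open hydroxy-aldehyde tautomer of 12 to give (4S)-4-[2-(benzyloxy)-6-hydroxyphenyl]-4-(4,5-dimethoxynaphthalen-1-yl)butan-2-ol F5 as both carbinol epimers. Buffered Dess–Martin oxidation converges them on (4S)-4-[2-(benzyloxy)-6-hydroxyphenyl]-4-(4,5-dimethoxynaphthalen-1-yl)butan-2-one F6, which rests partly as its cyclic hemiketal. Corey–Bakshi–Shibata reduction with the (R)-oxazaborolidine, which distinguishes methyl from the β-branched chain, should give (2S,4S)-4-[2-(benzyloxy)-6-hydroxyphenyl]-4-(4,5-dimethoxynaphthalen-1-yl)butan-2-ol F7, and the minor epimer is a separable diastereomer. An intramolecular Mitsunobu reaction (PPh3, DIAD, THF) closes O1–C2 with inversion to the (2R)-configured 16.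

3. Step 7.
- What may go wrong: acylation through the open hydroxy-aldehyde tautomer (O-acetylation of the phenol) instead of the lactol hydroxyl, so that no ionisable C2 leaving group is installed.
- Fallback: sets out from 12, returns at 16, and installs the leaving group under equilibrating conditions. Compound 12 is stirred with benzenesulfinic acid and CaCl2 in CH2Cl2. The exchange is reversible, and an open-chain α-hydroxy sulfone would revert, so only (4S)-5-(benzyloxy)-4-(4,5-dimethoxynaphthalen-1-yl)-2-(phenylsulfonyl)chroman F8 should accumulate. AlMe3 (CH2Cl2, −78 → 0 °C) expels sulfinate from F8, passes through 15 and delivers methyl as in step 8 to give 16.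

Further compounds
F1 | step 5 | ethyl (E)-3-[2-(benzyloxy)-6-hydroxyphenyl]prop-2-enoate | CCOC(=O)/C=C/c1c(O)cccc1OCc1ccccc1
F2 | step 5 | 5-(benzyloxy)-2H-chromen-2-one | O=C1C=Cc2c(OCc3ccccc3)cccc2O1
F3 | step 5 | (4,5-dimethoxynaphthalen-1-yl)boronic acid | COc1cccc2c(B(O)O)ccc(OC)c12
F4 | step 5 | (4S)-5-(benzyloxy)-4-(4,5-dimethoxynaphthalen-1-yl)chroman-2-one | COc1cccc2c([C@@H]3CC(=O)Oc4cccc(OCc5ccccc5)c43)ccc(OC)c12
F5 | step 8 | (4S)-4-[2-(benzyloxy)-6-hydroxyphenyl]-4-(4,5-dimethoxynaphthalen-1-yl)butan-2-ol (both C2 epimers) | COc1cccc2c([C@H](CC(C)O)c3c(O)cccc3OCc3ccccc3)ccc(OC)c12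
F6 | step 8 | (4S)-4-[2-(benzyloxy)-6-hydroxyphenyl]-4-(4,5-dimethoxynaphthalen-1-yl)butan-2-one | COc1cccc2c([C@H](CC(C)=O)c3c(O)cccc3OCc3ccccc3)ccc(OC)c12
F7 | step 8 | (2S,4S)-4-[2-(benzyloxy)-6-hydroxyphenyl]-4-(4,5-dimethoxynaphthalen-1-yl)butan-2-ol | COc1cccc2c([C@H](C[C@H](C)O)c3c(O)cccc3OCc3ccccc3)ccc(OC)c12
F8 | step 7 | (4S)-5-(benzyloxy)-4-(4,5-dimethoxynaphthalen-1-yl)-2-(phenylsulfonyl)chroman (both C2 epimers) | COc1cccc2c([C@@H]3CC(S(=O)(=O)c5ccccc5)Oc4cccc(OCc5ccccc5)c43)ccc(OC)c12
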